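Ring B carries a hidden local symmetry (clerodane numbering): C5 and C9 each bear a methyl group, C6 and C8 each bear oxygen, and both pairs flank C7 and C10. Ring B is therefore taken from a flat, C2v-symmetric 4,6-dimethylresorcinol dimethyl ether that carries a pent-4-ynyl chain on C10. An enantioselective, gold-catalysed dearomative 6-exo-dig cyclisation joins the internal alkyne carbon C4 to one of the two homotopic arene carbons (C5). This single operation closes ring A, creates the quaternary stereocentre C5, leaves the C4=C18 methylene and tells the two oxygens apart (C6 enol ether, C8 ketone). Every other stereocentre is then relayed from C5.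

Key step: step 5

Remark on numbering: ring A = C1, C2, C3, C4, C5, C10; ring B = C5, C6, C7, C8, C9, C10; C18 = methylene carbon on C4; C19 = methyl on C5; C17 = methyl on C8; C20 = methyl on C9; C11=C12 links C9 to the butenolide. α is the face of ring B that carries C19, β the other face. In this numbering the target is 1R,5R,6R,7S,8R,9R,10S (1β-OH, 10β-H, 6α-OAc, 7β-isobutyrate, 8β-OH, 9β side chain).

Assumption: 1, 2, 24 and all reagents named under Conditions are purchased; the antipode of the gold ligand that delivers (4aS)-8 is fixed by a first screen.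

Step 1
Reactants: 1 3,5-dimethoxybenzyl bromide; 2 4-bromo-1-(trimethylsilyl)but-1-yne
Product: 4 1,3-dimethoxy-5-[5-(trimethylsilyl)pent-4-yn-1-yl]benzene, via Grignard reagent 3 (not isolated)
Conditions: 2, Mg, THF, rt; then 1, Li2CuCl4 (3 mol%), THF, −20 °C → rt
Reagents that add atoms: none
Why: copper-catalysed sp3–sp3 Grignard cross-coupling of a benzylic bromide should join the benzylic carbon (C1) to the C2–C3–C4≡C18 unit, the silyl group masking the acidic alkyne C–H.

Step 2
Reactants: 4 1,3-dimethoxy-5-[5-(trimethylsilyl)pent-4-yn-1-yl]benzene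
Product: 5 2,4-dibromo-1,5-dimethoxy-3-[5-(trimethylsilyl)pent-4-yn-1-yl]benzene
Conditions: NBS (2.1 equiv), MeCN, 0 °C → rt, dark
Reagents that add atoms: N-bromosuccinimide O=C1CCC(=O)N1Br
Why: electrophilic aromatic bromination should place each bromine para to one methoxy group and ortho to the other, i.e. on the two carbons flanking the side chain, the crowded carbon between the two methoxy groups reacting last.

Step 3
Reactants: 5 2,4-dibromo-1,5-dimethoxy-3-[5-(trimethylsilyl)pent-4-yn-1-yl]benzene
Product: 6 1,5-dimethoxy-2,4-dimethyl-3-[5-(trimethylsilyl)pent-4-yn-1-yl]benzene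
Conditions: MeZnCl (3 equiv), Pd(OAc)2 (5 mol%), SPhos (10 mol%), THF, 60 °C
Reagents that add atoms: methylzinc chloride C[Zn]Cl
Why: twofold Negishi coupling should install the future C19 and C20 methyl groups, the bulky biarylphosphine coping with the di-ortho-substituted bromides and the neutral medium sparing the silylalkyne.

Step 4
Reactants: 6 1,5-dimethoxy-2,4-dimethyl-3-[5-(trimethylsilyl)pent-4-yn-1-yl]benzene
Product: 7 1,5-dimethoxy-2,4-dimethyl-3-(pent-4-yn-1-yl)benzene
Conditions: K2CO3 (0.2 equiv), MeOH, rt
Reagents that add atoms: none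
Why: base-catalysed methanolysis of the C(sp)–Si bond should free the terminal alkyne without touching anything else.

Step 5
Reactants: 7 1,5-dimethoxy-2,4-dimethyl-3-(pent-4-yn-1-yl)benzene
Product: 8 (4aS)-4-methoxy-1,4a-dimethyl-5-methylidene-5,6,7,8-tetrahydronaphthalen-2(4aH)-one (C8 ketone; C6 methyl enol ether; C9=C10; C4=C18; 5α-methyl)
Conditions: DTBM-SEGPHOS(AuCl)2 (5 mol%, the enantiomer that delivers (4aS)-8), AgSbF6 (10 mol%), H2O (2 equiv), CH2Cl2, −20 °C → rt
Reagents that add atoms: water O
Why: Proposed new method: cationic monovalent gold π-activates the terminal alkyne, the electron-rich arene carbon C5 (ortho to one methoxy group, para to the other) attacks the internal alkyne carbon C4 anti to gold, the C5 methyl forbids rearomatisation, water adds to the para oxocarbenium carbon C8 and expels methanol, and protodeauration leaves the C4=C18 methylene; the closest known reaction type is the gold-catalysed dearomative ipso-cyclisation of para-methoxyaryl and phenol alkynes to spirocyclohexadienones, moved here to a ring-fused closure. Ring A closes in the 6-exo-dig mode (Markovnikov attack at C4; the 7-endo path would need attack at the terminal carbon). The single new stereocentre C5 is controlled by the catalyst: the two faces of C5 are enantiotopic in the C2v-symmetric arene and the chiral bisphosphine digold complex must select one of them. The step needs carbocyclisation to outrun alkyne hydration, which the tethered, doubly activated nucleophile and the small amount of water should favour. It needs the carbonyl to form at C8 and not at C6, which the substrate secures because C8 gives the cross-conjugated para-quinoid dienone and C6 is shielded by the new quaternary centre. Only C5 and C9 can reach C4 through a six-membered ring, so no other constitutional isomer is expected.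

Step 6
Reactants: 8 (4aS)-4-methoxy-1,4a-dimethyl-5-methylidene-5,6,7,8-tetrahydronaphthalen-2(4aH)-one
Product: 11 9β-ethynyl ketone (C8 ketone; C6 methyl enol ether C6=C7; C1=C10; C4=C18; 5α-methyl; 9α-methyl), via potassium dienolate 9 (not isolated), via silylalkyne 10 (not isolated)
Conditions: KN(SiMe3)2 (1.1 equiv), THF, −78 °C; TMS-EBX (1.3 equiv), −78 → −20 °C; Bu4NF (1.5 equiv), 0 °C
Reagents that add atoms: 1-[(trimethylsilyl)ethynyl]-1,2-benziodoxol-3(1H)-one (TMS-EBX) C[Si](C)(C)C#CI1OC(=O)c2ccccc12
Why: γ-deprotonation at C1 gives the extended enolate, which should undergo electrophilic alkynylation by the ethynylbenziodoxolone at its α-carbon C9 (deconjugative α-functionalisation) anti to the pseudoaxial C19 methyl, so that the ethynyl group ends β, C20 ends α and the double bond moves to C1=C10.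

Step 7
Reactants: 11 9β-ethynyl ketone
Product: 13 9β-ethynyl enone (C6 ketone; C7=C8 carrying C17; C1=C10; C4=C18; 5α-methyl; 9α-methyl), via tertiary carbinol 12 (not isolated)
Conditions: MeLi (3.5 equiv), THF, −78 → 0 °C; then 1 M HCl, THF, rt
Reagents that add atoms: methyllithium [Li]C
Why: Stork–Danheiser transposition, i.e. 1,2-addition of methyllithium to the C8 carbonyl of the vinylogous ester followed by acid hydrolysis of the enol ether and loss of water, should give the C6 ketone conjugated to C7=C8 with C17 in place; the C8 carbinol configuration is erased and one equivalent of MeLi is spent on the alkyne C–H.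

Step 8
Reactants: 13 9β-ethynyl enone
Product: 14 7β,8β-epoxy ketone of 13
Conditions: 30% H2O2, NaOH (0.5 equiv), MeOH, 0 °C → rt
Reagents that add atoms: hydrogen peroxide OO
Why: Weitz–Scheffer nucleophilic epoxidation should touch only the electron-poor C7=C8 bond, hydroperoxide adding to C8 on the β face, anti to the C20 methyl and past the slim ethynyl group on C9.

Step 9
Reactants: 14 7β,8β-epoxy ketone
Product: 15 8β-hydroxy-8α-methyl C6 ketone (C7 methylene)
Conditions: SmI2 (2.2 equiv), THF/MeOH, −90 °C
Reagents that add atoms: none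
Why: reduction of an α,β-epoxy ketone by divalent samarium cleaves the Cα–O bond (C7–O) and should leave the tertiary C8 oxygen untouched, hence 8β-OH with C17 α.

Step 10
Reactants: 15 8β-hydroxy-8α-methyl C6 ketone
Product: 18 7β,8β-dihydroxy C6 ketone, via bis-silyl enol ether 16 (not isolated), via silyloxy ketone 17 (not isolated)
Conditions: TMSOTf (3 equiv), Et3N (5 equiv), CH2Cl2, −78 → 0 °C; DMDO (1.1 equiv), acetone, −78 °C; citric acid (cat.), MeOH, rt
Reagents that add atoms: dimethyldioxirane CC1(C)OO1
Why: Rubottom oxidation: the silyl enol ether C6=C7 is by far the most electron-rich alkene and should be epoxidised on the β face because the α face of C7 is closed by the two syn-axial methyls C19 and C20, silyl shift and methanolysis then giving the equatorial 7β-hydroxy ketone.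

Step 11
Reactants: 18 7β,8β-dihydroxy C6 ketone
Product: 19 7β-isobutyryloxy-8β-hydroxy C6 ketone
Conditions: i-PrCOCl (1.5 equiv), pyridine, DMAP (cat.), CH2Cl2, 0 °C
Reagents that add atoms: isobutyryl chloride CC(C)C(Cl)=O
Why: DMAP-catalysed esterification should acylate the only secondary hydroxyl (C7), the tertiary C8 hydroxyl being inert under these conditions.

Step 12
Reactants: 19 7β-isobutyryloxy-8β-hydroxy C6 ketone
Product: 20 6α,8β-diol 7β-isobutyrate
Conditions: Me4NBH(OAc)3 (5 equiv), MeCN/AcOH (1:1), −30 °C
Reagents that add atoms: none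
Why: Evans–Saksena reduction: the axial 8β-hydroxyl binds boron and should deliver hydride intramolecularly to the β face of the C6 carbonyl (1,3-anti), giving the equatorial 6α-alcohol while the ester is left alone.

Step 13
Reactants: 20 6α,8β-diol 7β-isobutyrate
Product: 21 6α-acetate 7β-isobutyrate 8β-ol (C1=C10; C4=C18; 9β-ethynyl)
Conditions: Ac2O, pyridine, DMAP (cat.), CH2Cl2, rt
Reagents that add atoms: acetic anhydride CC(=O)OC(C)=O
Why: DMAP-catalysed acetylation should take the secondary C6 hydroxyl and leave the tertiary C8 hydroxyl free.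

Step 14
Reactants: 21 6α-acetate 7β-isobutyrate 8β-ol
Product: 22 1β,10β-epoxide of 21
Conditions: VO(acac)2 (5 mol%), t-BuOOH (1.5 equiv), CH2Cl2, 0 °C → rt
Reagents that add atoms: tert-butyl hydroperoxide CC(C)(C)OO
Why: hydroxyl-directed epoxidation: the vanadate ester of the homoallylic, axial 8β-hydroxyl should deliver oxygen to the β face of C1=C10 only (the α face is blocked by C19 and C20 in any case), the remote C4=C18 methylene and the alkyne being out of reach.

Step 15
Reactants: 22 1β,10β-epoxide
Product: 23 1β,8β-diol 6α-acetate 7β-isobutyrate having 10β-H (trans-decalin; 9β-ethynyl; C4=C18)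
Conditions: Cp2TiCl2 (0.3 equiv), Mn (3 equiv), 2,4,6-collidine·HCl (2.5 equiv), H2O (10 equiv), THF, rt
Reagents that add atoms: none
Why: Nugent–RajanBabu reductive epoxide opening: trivalent titanium cleaves the C10–O bond to the tertiary C10 radical and keeps the 1β-oxygen, and hydrogen-atom transfer from the titanium aqua complex should arrive on the open β face (α is shielded by the axial C19 and C20 methyls), setting 10β-H and the trans ring fusion.

Step 16
Reactants: 23 1β,8β-diol 6α-acetate 7β-isobutyrate; 24 4-bromofuran-2(5H)-one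
Product: 26 target compound CNP0215764.1, via vinylstannane 25 (not isolated)
Conditions: Bu3SnH (1.2 equiv), PdCl2(PPh3)2 (5 mol%), THF, 0 °C; then 24 (1.5 equiv), Pd2(dba)3 (5 mol%), AsPh3 (20 mol%), CuI (20 mol%), DMF, 45 °C
Reagents that add atoms: none
Why: palladium-catalysed syn-hydrostannation should place tin on the terminal carbon away from the quaternary C9 and fix the E geometry, and Stille coupling with the bromobutenolide then proceeds with retention and tolerates the free hydroxyls, the esters and the C4=C18 methylene.

Compound list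
1 | 3,5-dimethoxybenzyl bromide | COc1cc(CBr)cc(OC)c1 | starting material
2 | 4-bromo-1-(trimethylsilyl)but-1-yne | C[Si](C)(C)C#CCCBr | starting material
3 | [4-(trimethylsilyl)but-3-yn-1-yl]magnesium bromide | C[Si](C)(C)C#CCC[Mg]Br | intermediate
4 | 1,3-dimethoxy-5-[5-(trimethylsilyl)pent-4-yn-1-yl]benzene | COc1cc(CCCC#C[Si](C)(C)C)cc(OC)c1 | intermediate
5 | 2,4-dibromo-1,5-dimethoxy-3-[5-(trimethylsilyl)pent-4-yn-1-yl]benzene | COc1cc(OC)c(Br)c(CCCC#C[Si](C)(C)C)c1Br | intermediate
6 | 1,5-dimethoxy-2,4-dimethyl-3-[5-(trimethylsilyl)pent-4-yn-1-yl]benzene | COc1cc(OC)c(C)c(CCCC#C[Si](C)(C)C)c1C | intermediate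
7 | 1,5-dimethoxy-2,4-dimethyl-3-(pent-4-yn-1-yl)benzene | COc1cc(OC)c(C)c(CCCC#C)c1C | intermediate
8 | (4aS)-4-methoxy-1,4a-dimethyl-5-methylidene-5,6,7,8-tetrahydronaphthalen-2(4aH)-one | C=C1CCCC2=C(C)C(=O)C=C(OC)[C@@]12C | intermediate
9 | potassium dienolate of 8 (O–C8=C9; C10=C1) | C=C1CCC=C2[C@@]1(C)C(OC)=CC([O-])=C2C.[K+] | intermediate
10 | 9β-[(trimethylsilyl)ethynyl] ketone (silylated form of 11) | C=C1CCC=C2[C@@]1(C)C(OC)=CC(=O)[C@]2(C)C#C[Si](C)(C)C | intermediate
11 | 9β-ethynyl ketone (C8 ketone; C6 methyl enol ether; C1=C10; C4=C18; 5α,9α-dimethyl) | C=C1CCC=C2[C@@]1(C)C(OC)=CC(=O)[C@]2(C)C#C | intermediate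
12 | C8 methyl carbinol of 11 (8β-methyl-8α-ol drawn; the C8 epimer converges) | C=C1CCC=C2[C@@]1(C)C(OC)=C[C@@](C)(O)[C@]2(C)C#C | intermediate
13 | 9β-ethynyl enone (C6 ketone; C7=C8 carrying C17; C1=C10; C4=C18; 5α,9α-dimethyl) | C=C1CCC=C2[C@@]1(C)C(=O)C=C(C)[C@]2(C)C#C | intermediate
14 | 7β,8β-epoxy ketone of 13 | C=C1CCC=C2[C@@]1(C)C(=O)[C@@H]3O[C@]3(C)[C@]2(C)C#C | intermediate
15 | 8β-hydroxy-8α-methyl C6 ketone | C=C1CCC=C2[C@@]1(C)C(=O)C[C@](C)(O)[C@]2(C)C#C | intermediate
16 | C6 trimethylsilyl enol ether (C6=C7) carrying 8β-OSiMe3 | C=C1CCC=C2[C@@]1(C)C(O[Si](C)(C)C)=C[C@](C)(O[Si](C)(C)C)[C@]2(C)C#C | intermediate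
17 | 7β,8β-bis(trimethylsilyloxy) C6 ketone | C=C1CCC=C2[C@@]1(C)C(=O)[C@H](O[Si](C)(C)C)[C@](C)(O[Si](C)(C)C)[C@]2(C)C#C | intermediate
18 | 7β,8β-dihydroxy C6 ketone | C=C1CCC=C2[C@@]1(C)C(=O)[C@H](O)[C@](C)(O)[C@]2(C)C#C | intermediate
19 | 7β-isobutyryloxy-8β-hydroxy C6 ketone | C=C1CCC=C2[C@@]1(C)C(=O)[C@H](OC(=O)C(C)C)[C@](C)(O)[C@]2(C)C#C | intermediate
20 | 6α,8β-diol 7β-isobutyrate | C=C1CCC=C2[C@@]1(C)[C@@H](O)[C@H](OC(=O)C(C)C)[C@](C)(O)[C@]2(C)C#C | intermediate
21 | 6α-acetate 7β-isobutyrate 8β-ol (C1=C10; C4=C18; 9β-ethynyl) | C=C1CCC=C2[C@@]1(C)[C@@H](OC(C)=O)[C@H](OC(=O)C(C)C)[C@](C)(O)[C@]2(C)C#C | intermediate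
22 | 1β,10β-epoxide of 21 | C=C1CC[C@H]3O[C@@]32[C@@]1(C)[C@@H](OC(C)=O)[C@H](OC(=O)C(C)C)[C@](C)(O)[C@]2(C)C#C | intermediate
23 | 1β,8β-diol 6α-acetate 7β-isobutyrate, 10β-H, 9β-ethynyl | C=C1CC[C@@H](O)[C@H]2[C@@]1(C)[C@@H](OC(C)=O)[C@H](OC(=O)C(C)C)[C@](C)(O)[C@]2(C)C#C | intermediate
24 | 4-bromofuran-2(5H)-one | O=C1C=C(Br)CO1 | starting material
25 | (E)-vinylstannane from 23 (C11=C12; tributyltin on C12) | C=C1CC[C@@H](O)[C@H]2[C@@]1(C)[C@@H](OC(C)=O)[C@H](OC(=O)C(C)C)[C@](C)(O)[C@]2(C)/C=C/[Sn](CCCC)(CCCC)CCCC | intermediate
26 | CNP0215764.1 (1R,5R,6R,7S,8R,9R,10S; clerodane numbering) | C=C1CC[C@@H](O)[C@H]2[C@@]1(C)[C@@H](OC(C)=O)[C@H](OC(=O)C(C)C)[C@](C)(O)[C@]2(C)/C=C/C1=CC(=O)OC1 | target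

Total step count: 16. Longest linear sequence: 16 steps (1 → 26; 2 and 24 enter as purchased partners).

Steps most likely to fail

Step 5 (Proposed new method). Hydration of the alkyne to the methyl ketone may outrun the ipso attack, or the chiral gold complex may not discriminate the two enantiotopic faces of C5. The fallback uses known palladium chemistry and sets out from 7. Markovnikov bromoboration of the alkyne with B-bromo-9-BBN and protonolysis with acetic acid should give the 2-bromoalkene 3-(4-bromopent-4-en-1-yl)-1,5-dimethoxy-2,4-dimethylbenzene F1. One equivalent of BBr3 at −78 °C should cleave one of the two equivalent methyl ethers to the phenol 3-(4-bromopent-4-en-1-yl)-5-methoxy-2,4-dimethylphenol F2. An enantioselective palladium-catalysed dearomative cyclisation of the phenolate then follows (zerovalent palladium from Pd2(dba)3, a P-chiral biaryl monophosphine, K2CO3, toluene, 90 °C). As in the known closures of meta-tethered para-alkylphenols to 4a-alkyl dienones, the carbon para to the phenolate oxygen (C5) attacks the alkenylpalladium bromide. This comes back to the route at 8.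

Step 6. The hindered extended enolate may react at oxygen or at C1, or may be oxidised by the iodane and dimerise, so that the C9 quaternary centre is not formed cleanly. The fallback sets out from 8: the same potassium dienolate is treated with trichloroethylene, which forms dichloroacetylene in the flask and is attacked by the enolate carbon C9, to give the 9β-[(E)-1,2-dichlorovinyl] ketone F3. Excess MeLi then does two jobs in one flask: elimination and chlorine–lithium exchange to the lithium acetylide, and the 1,2-addition of step 7. Acidic work-up as in step 7 comes back to the route at 13.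

Step 10. During enol silylation the tertiary silyloxy group may be lost by β-elimination back to the enone, or the oxidant may attack the enol ether from the α face. The fallback sets out from 13 and uses a syn-dihydroxylation instead of the epoxidation, reduction and enolate oxidation sequence. Permanganate (KMnO4, MgSO4, acetone/H2O, −30 °C) prefers the electron-poor conjugated C7=C8 bond and should add both oxygens in one event from the β face. It comes back to the route at 18 and by-passes 14 to 17; no further compound arises (F0).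

Further compounds
F1 | step 5 | 3-(4-bromopent-4-en-1-yl)-1,5-dimethoxy-2,4-dimethylbenzene | COc1cc(OC)c(C)c(CCCC(Br)=C)c1C
F2 | step 5 | 3-(4-bromopent-4-en-1-yl)-5-methoxy-2,4-dimethylphenol | COc1cc(O)c(C)c(CCCC(Br)=C)c1C
F3 | step 6 | 9β-[(E)-1,2-dichlorovinyl] ketone (otherwise as 11) | C=C1CCC=C2[C@@]1(C)C(OC)=CC(=O)[C@]2(C)/C(Cl)=C\Cl
F0 | step 10 | none | none
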